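## The problem

1. The target 17 is a 2-aryl-3-(hydroxymethyl)-2,3-dihydrobenzofuran neolignan. Ring B is fused to a five-membered oxygen ring (O1, C2, C3, C3a, C7a) that carries ring A (3,4,5-trimethoxyphenyl) on C2 and the hydroxymethyl carbon C9 on C3, and ring B bears an (E)-3-hydroxyprop-1-enyl chain at C5.
2. The only stereocentres, C2 (R) and C3 (S), are adjacent and trans, and both their relative and absolute configuration must be fixed.
3. C2 is a benzylic ether carbon next to an electron-rich arene, so it can ionise, re-close and settle trans to the C3 substituent, whereas C3 has no such escape. C3 can therefore control C2 but not the reverse, and the absolute configuration is safest when stored at C3.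
4. The fragile parts are the cinnamyl-type allylic alcohol (acid, oxidants, electrophiles), the C2–O1 benzylic ether (acid, hydrogenolysis), the two oxygenated arenes (electrophiles, oxidants) and the dihydrofuran ring, which opens or aromatises once C3 stands next to a carbonyl group.
5. The side chain should therefore arrive late, and C9 is best kept away from the carbonyl oxidation level.
6. The feature that invites a key step is the chain C2–C3–C9: C2 carries ring A and O1, C3 carries ring B, and C9 carries oxygen. This 1,3-dioxygenated three-carbon unit is the trace of a trans-1,2-diarylcyclopropane opened between C2 and C9, with an electrophile on C9 and the ring-B phenol oxygen, five atoms away, on C2.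

## Retrosynthesis

**Side chain (C5–chain bond).** The allylic alcohol of 17 is taken back to enoate 15, and the bond between C5 and the chain is cut to give aryl bromide 13 and methyl acrylate 14. A Heck coupling is preferred to carrying an alkene through the synthesis, because an alkene would not survive the mercury electrophile of the key step. It is also preferred to a formyl handle, which would need redox corrections around the borohydride step. Bromide 13 has lost three carbons and the acid-sensitive allylic alcohol. The forward steps must couple an electron-rich aryl bromide beside a free primary alcohol and reduce the ester in the 1,2 sense only.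

**C9–O bond.** The hydroxyl on C9 of 13 is traced to the carbon–mercury bond of alkylmercuric chloride 11. Mercury is what the ring-forming electrophile leaves on C9; a proton in its place would leave a methyl group that cannot be oxidised afterwards. Compound 11 is no simpler in skeleton, but it is the direct product of the key step. The forward reaction must capture a primary radical with oxygen faster than it is reduced and leave the aryl bromide alone.

**Key disconnection (O1–C2 cut, C2–C9 joined).** In 11 the O1–C2 bond is cut and C2 is reconnected to C9, which gives the trans-diarylcyclopropane phenol 9. Unlike cuts at C2–C3 or C3–C3a, this removes the heterocycle and the C2 stereocentre in one move. The precursor's two stereocentres are locked in a three-membered ring and cannot epimerise. The forward reaction must send the electrophile to the unsubstituted ring carbon, open the ring towards the carbon bearing ring A, and close with the phenol on the face opposite the breaking bond.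

**Aryl–cyclopropane bond (future C3–C3a).** Phenol 9 comes from its methoxymethyl ether 8, and the bond between the cyclopropane and ring B is cut to give cyclopropylboronate 5 and aryl iodide 7. Cutting at ring B and not at ring A puts boron on the carbon that becomes C3, so the centre carrying the absolute configuration is made in a separable, auxiliary-bearing intermediate. It also lets the iodine/bromine difference of 7 decide the coupling site. The forward reaction must retain configuration at the cyclopropyl carbon and react at C–I, not C–Br.

**Cyclopropane methylene and boronate.** The methylene carbon of 5 (the future C9) is removed to give alkenylboronate 4, which goes back through catechol ester 3 to alkyne 1 and the C2-symmetric diol 2. The diol serves twice: as a robust protecting group for boron and as the source of separable diastereomers. The forward reactions are an anti-Markovnikov syn hydroboration and a stereospecific methylene transfer to the E alkene.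

**Protected phenol.** Iodide 7 is the methoxymethyl ether of 4-bromo-2-iodophenol 6. The acetal withstands alkoxide and palladium and comes off under acid too dilute to protonate the cyclopropane.

## Roads not taken

**Alternative 1:** The cut is double, C2–C3 and O1–C2, dividing the heterocycle into the nitrovinylphenol A1 and a one-carbon unit from the benzylic sulfonium salt A2. A carbonate base makes the ylide from A2, and its carbon adds to the alkene carbon of A1 attached to ring B (C2–C3). The phenoxide then displaces the sulfide from the former ylide carbon (O1–C2), giving the trans nitromethyl compound A3.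
- Merits: two ring bonds in one operation, both partners one or two steps from catalogue compounds, and trans geometry from the displacement.
- Weak points: absolute control needs a chiral sulfide in place of the dimethyl sulfide unit of A2, and induction with a semi-stabilised benzylic ylide is much less secure than with ester-stabilised ylides. The nitromethyl group must also become CH2OH through a Nef reaction to aldehyde A4 and a reduction. In A4, C3 is next to a carbonyl and β to the ring oxygen, the situation in which the ring opens by β-elimination or aromatises. The usual Nef conditions also threaten the C2 ether and the electron-rich rings.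
- Comparison: this road is about two steps shorter and its key step builds more. The chosen plan sets against that a C9 that arrives at the alcohol oxidation level without any C3 carbonyl, and an absolute configuration taken from a separable, configurationally locked cyclopropane.

**Alternative 2:** The cut is C2–C3. Rh2(S-PTTL)4 or its enantiomer decomposes the aryldiazoacetate A5, and the carbenoid inserts into the benzylic ether C–H bond to close the ring as the cis ester A6. Base epimerisation at C3 gives the trans ester A7, and hydride reduction leads to bromide 13, where this road meets the chosen one.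
- Merits: catalytic enantiocontrol, a reaction class established for this ring system with electron-rich benzyl ethers, and C9 delivered as an ester.
- Weak points: the insertion gives cis, so an ester enolate β to the ring oxygen must be passed, with ring opening as the side reaction. After that correction the absolute configuration rests on C2 alone, the ionisable centre. A5 needs about four steps, including a diazo transfer.
- Comparison: in precedent and catalytic induction this road is better than the chosen plan, at about the same step count. The chosen plan sets against it a trans ring formed directly with no epimerisation, chirality stored at the non-ionisable C3, and stereochemical purity secured by separating diastereomers, not by a catalyst's facial selectivity.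

**Alternative 3:** The cut is C3–C3a, together with C9–O. The aryl radical generated from the iodide of allylic aryl ether A8 cyclises 5-exo-trig onto the vinyl group. The resulting primary C9 radical is trapped by a persistent nitroxide to give A9, and reductive N–O cleavage leads to 13.
- Merits: A8 is made quickly from 6 and an enantioenriched allylic partner, C9–O forms in the ring-forming step, conditions are mild, and iodide-over-bromide selectivity is secure.
- Weak points: the trans/cis ratio is decided only kinetically by the C2 aryl group. The cis isomer cannot be corrected, because equilibration through C2 would turn it into the enantiomer of the trans series. A8 is a benzylic and allylic aryl ether prone to ionisation, racemisation and allylic transposition, and it alone carries the absolute configuration.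
- Comparison: this road is two to three steps shorter, which is conceded. The chosen plan sets against it a stereospecific trans relationship and a configuration held at C3. The same C9 radical appears in step 7 of the chosen route.

Key step: step 6

Assumption: diol 2 is taken as a catalogue compound, and the enantiomer used is taken to be the one that favours the (1S,2S)-cyclopropane 5; the two diastereomers are separable.

## Route

Step 1
Reactants: 1 5-ethynyl-1,2,3-trimethoxybenzene; 2 threo-1,4-dimethoxy-1,1,4,4-tetraphenylbutane-2,3-diol (enantiomer chosen for the cyclopropane configuration of 5)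
Product: 4 trans-4,5-bis[methoxy(diphenyl)methyl]-2-[(E)-2-(3,4,5-trimethoxyphenyl)ethenyl]-1,3,2-dioxaborolane, via catechol boronate 3 (not isolated)
Conditions: catecholborane, Cy2BH (10 mol %), THF, rt; then 2, rt
Reagents that add atoms: catecholborane, B1Oc2ccccc2O1
Why: Syn hydroboration of the terminal arylalkyne (Brown hydroboration, accelerated by catalytic Cy2BH) places boron on the terminal carbon and fixes the E geometry; the labile catechol ester is then exchanged for diol 2, whose dioxaborolane is robust enough for chromatography.

Step 2
Reactants: 4 trans-4,5-bis[methoxy(diphenyl)methyl]-2-[(E)-2-(3,4,5-trimethoxyphenyl)ethenyl]-1,3,2-dioxaborolane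
Product: 5 trans-4,5-bis[methoxy(diphenyl)methyl]-2-[(1S,2S)-2-(3,4,5-trimethoxyphenyl)cyclopropyl]-1,3,2-dioxaborolane
Conditions: CH2N2 (excess), Pd(OAc)2 (5 mol %), Et2O, 0 °C; separation of the diastereomers on SiO2
Reagents that add atoms: diazomethane, C=[N+]=[N-]
Why: Pd(OAc)2-catalysed methylene transfer from diazomethane to alkenylboronates is stereospecific, so the E alkene should give only trans-cyclopropanes; the C2-symmetric auxiliary differentiates the two faces and makes the two trans isomers separable diastereomers, which secures a single stereoisomer whatever the facial ratio. Both cyclopropane stereocentres are set here.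

Step 3
Reactants: 6 4-bromo-2-iodophenol
Product: 7 4-bromo-2-iodo-1-(methoxymethoxy)benzene
Conditions: MOMCl, i-Pr2NEt, CH2Cl2, 0 °C to rt
Reagents that add atoms: chloromethyl methyl ether, COCCl
Why: O-alkylation of the phenol with an α-chloro ether (Williamson-type etherification) gives an acetal that tolerates alkoxide base and zerovalent palladium and leaves both carbon–halogen bonds untouched.

Step 4
Reactants: 5 trans-4,5-bis[methoxy(diphenyl)methyl]-2-[(1S,2S)-2-(3,4,5-trimethoxyphenyl)cyclopropyl]-1,3,2-dioxaborolane; 7 4-bromo-2-iodo-1-(methoxymethoxy)benzene
Product: 8 4-bromo-1-(methoxymethoxy)-2-[(1S,2S)-2-(3,4,5-trimethoxyphenyl)cyclopropyl]benzene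
Conditions: Pd(PPh3)4 (10 mol %), KOt-Bu (1 M in t-BuOH), DME, 85 °C; 7 (1.3 equiv)
Reagents that add atoms: none
Why: Suzuki–Miyaura coupling: oxidative addition of zerovalent palladium to C–I is much faster than to C–Br, the alkoxide activates the hindered boronate as its ate complex, and a cyclopropyl group is transferred with retention, so the configuration of the carbon that becomes C3 is carried over.

Step 5
Reactants: 8 4-bromo-1-(methoxymethoxy)-2-[(1S,2S)-2-(3,4,5-trimethoxyphenyl)cyclopropyl]benzene
Product: 9 4-bromo-2-[(1S,2S)-2-(3,4,5-trimethoxyphenyl)cyclopropyl]phenol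
Conditions: HCl (2 M), MeOH–THF, rt to 40 °C
Reagents that add atoms: none
Why: Acid-catalysed acetal exchange with methanol releases the phenol; a cyclopropane that carries only donor aryl groups should not be protonated by dilute methanolic HCl at this temperature, so the ring should survive.

Step 6
Reactants: 9 4-bromo-2-[(1S,2S)-2-(3,4,5-trimethoxyphenyl)cyclopropyl]phenol
Product: 11 chloro{[(2R,3R)-5-bromo-2-(3,4,5-trimethoxyphenyl)-2,3-dihydro-1-benzofuran-3-yl]methyl}mercury, via alkylmercuric trifluoroacetate 10 (not isolated)
Conditions: Hg(OCOCF3)2 (1.1 equiv), CH2Cl2, −20 to 0 °C; then sat. aq NaCl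
Reagents that add atoms: Hg(OCOCF3)2, FC(F)(F)C(=O)O[Hg]OC(=O)C(F)(F)F; NaCl, [Na+].[Cl-]
Why: Proposed new method: Hg(OCOCF3)2 should attack the unsubstituted cyclopropane carbon of 9 (the future C9) at its corner, the bond from that carbon to the carbon bearing ring A lengthens as positive charge builds up there, and the ortho phenol oxygen of ring B captures that carbon, so that O1–C2 forms while C2–C9 breaks and C9 keeps the mercury. The closest known reactions are the intermolecular solvomercuration of trans-1,2-diarylcyclopropanes, which goes with inversion at the benzylic carbon, and the intramolecular alkoxymercuration of cyclopropanealkanols; a phenol tethered to a diarylcyclopropane has not been shown as the internal nucleophile. The dihydrofuran ring closes in a 5-exo-tet mode, the breaking C2–C9 bond lying outside the new ring. C2 is the only new stereocentre and is set by backside displacement relative to the untouched cyclopropane carbon that becomes C3, which gives the 2,3-trans isomer; a free benzylic cation would close to the same trans ring for steric reasons, so the outcome does not depend on the timing of the two bond changes. The step needs cleavage towards C2 and not towards C3: ring A is a net donor, ring B is held close to an unsubstituted phenyl ring because the bromine meta to the cyclopropane offsets the ortho hydroxyl, and only cleavage towards C2 can be assisted by the phenol. It also needs the three-membered ring to react faster than the two electron-rich arenes, as is usual for arylcyclopropanes with divalent mercury; the reagent is therefore kept near one equivalent at low temperature, and any aryl–mercury bond that does form is removed by borohydride in step 7. Exchange of trifluoroacetate for chloride then gives a neutral alkylmercuric chloride that can be chromatographed or crystallised.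

Step 7
Reactants: 11 chloro{[(2R,3R)-5-bromo-2-(3,4,5-trimethoxyphenyl)-2,3-dihydro-1-benzofuran-3-yl]methyl}mercury
Product: 13 [(2R,3S)-5-bromo-2-(3,4,5-trimethoxyphenyl)-2,3-dihydro-1-benzofuran-3-yl]methanol, via primary hydroperoxide 12 (not isolated)
Conditions: NaBH4, O2 (saturated solution, continuous stream), DMF, 0 °C to rt
Reagents that add atoms: dioxygen, O=O
Why: Oxidative demercuration: NaBH4 converts the alkylmercuric chloride into the alkylmercuric hydride, which fragments to the primary C9 radical; in oxygen-saturated DMF this radical should be captured by O2 faster than it abstracts hydrogen, and the hydroperoxide is reduced in the flask to the alcohol. The radical is exocyclic, so neither stereocentre is touched (the change of the C3 descriptor from R to S reflects only substituent priority), and the aryl bromide is inert to borohydride.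

Step 8
Reactants: 13 [(2R,3S)-5-bromo-2-(3,4,5-trimethoxyphenyl)-2,3-dihydro-1-benzofuran-3-yl]methanol; 14 methyl acrylate
Product: 15 methyl (E)-3-[(2R,3S)-3-(hydroxymethyl)-2-(3,4,5-trimethoxyphenyl)-2,3-dihydro-1-benzofuran-5-yl]prop-2-enoate
Conditions: Pd(OAc)2 (5 mol %), P(o-tol)3 (10 mol %), Et3N, DMF, 100 °C
Reagents that add atoms: none
Why: Mizoroki–Heck reaction: oxidative addition to the aryl bromide, syn carbopalladation of the acrylate at its unsubstituted carbon and syn β-hydride elimination give the E cinnamate; the free alcohol and the benzylic ether are tolerated under these basic conditions.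

Step 9
Reactants: 15 methyl (E)-3-[(2R,3S)-3-(hydroxymethyl)-2-(3,4,5-trimethoxyphenyl)-2,3-dihydro-1-benzofuran-5-yl]prop-2-enoate
Product: 17 (E)-3-[(2R,3S)-3-(hydroxymethyl)-2-(3,4,5-trimethoxyphenyl)-2,3-dihydro-1-benzofuran-5-yl]prop-2-en-1-ol, via enal 16 (not isolated)
Conditions: i-Bu2AlH (4 equiv), THF, −78 to 0 °C; aq potassium sodium tartrate
Reagents that add atoms: none
Why: i-Bu2AlH reduces α,β-unsaturated esters in the 1,2 sense through the enal to the allylic alcohol without touching the alkene; the excess covers the free hydroxyl, and the neutral tartrate work-up spares the acid-sensitive cinnamyl alcohol and the C2 benzylic ether.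

## Compound list

1 | 5-ethynyl-1,2,3-trimethoxybenzene | C#Cc1cc(OC)c(OC)c(OC)c1 | starting material
2 | threo-1,4-dimethoxy-1,1,4,4-tetraphenylbutane-2,3-diol (one enantiomer; the SMILES of 2, 4 and 5 omit the configuration of the diol) | COC(c1ccccc1)(c1ccccc1)C(O)C(O)C(OC)(c1ccccc1)c1ccccc1 | starting material
3 | 2-[(E)-2-(3,4,5-trimethoxyphenyl)ethenyl]-1,3,2-benzodioxaborole | COc1cc(/C=C/B2Oc3ccccc3O2)cc(OC)c1OC | intermediate
4 | trans-4,5-bis[methoxy(diphenyl)methyl]-2-[(E)-2-(3,4,5-trimethoxyphenyl)ethenyl]-1,3,2-dioxaborolane | COc1cc(/C=C/B2OC(C(OC)(c3ccccc3)c3ccccc3)C(C(OC)(c3ccccc3)c3ccccc3)O2)cc(OC)c1OC | intermediate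
5 | trans-4,5-bis[methoxy(diphenyl)methyl]-2-[(1S,2S)-2-(3,4,5-trimethoxyphenyl)cyclopropyl]-1,3,2-dioxaborolane | COc1cc([C@H]2C[C@@H]2B4OC(C(OC)(c5ccccc5)c5ccccc5)C(C(OC)(c5ccccc5)c5ccccc5)O4)cc(OC)c1OC | intermediate
6 | 4-bromo-2-iodophenol | Oc1ccc(Br)cc1I | starting material
7 | 4-bromo-2-iodo-1-(methoxymethoxy)benzene | COCOc1ccc(Br)cc1I | intermediate
8 | 4-bromo-1-(methoxymethoxy)-2-[(1S,2S)-2-(3,4,5-trimethoxyphenyl)cyclopropyl]benzene | COc1cc([C@H]2C[C@@H]2c3cc(Br)ccc3OCOC)cc(OC)c1OC | intermediate
9 | 4-bromo-2-[(1S,2S)-2-(3,4,5-trimethoxyphenyl)cyclopropyl]phenol | COc1cc([C@H]2C[C@@H]2c3cc(Br)ccc3O)cc(OC)c1OC | intermediate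
10 | {[(2R,3R)-5-bromo-2-(3,4,5-trimethoxyphenyl)-2,3-dihydro-1-benzofuran-3-yl]methyl}mercury trifluoroacetate | COc1cc([C@@H]2Oc3ccc(Br)cc3[C@H]2C[Hg]OC(=O)C(F)(F)F)cc(OC)c1OC | intermediate
11 | chloro{[(2R,3R)-5-bromo-2-(3,4,5-trimethoxyphenyl)-2,3-dihydro-1-benzofuran-3-yl]methyl}mercury | COc1cc([C@@H]2Oc3ccc(Br)cc3[C@H]2C[Hg]Cl)cc(OC)c1OC | intermediate
12 | (2R,3S)-5-bromo-3-(hydroperoxymethyl)-2-(3,4,5-trimethoxyphenyl)-2,3-dihydro-1-benzofuran | COc1cc([C@@H]2Oc3ccc(Br)cc3[C@H]2COO)cc(OC)c1OC | intermediate
13 | [(2R,3S)-5-bromo-2-(3,4,5-trimethoxyphenyl)-2,3-dihydro-1-benzofuran-3-yl]methanol | COc1cc([C@@H]2Oc3ccc(Br)cc3[C@H]2CO)cc(OC)c1OC | intermediate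
14 | methyl acrylate | C=CC(=O)OC | starting material
15 | methyl (E)-3-[(2R,3S)-3-(hydroxymethyl)-2-(3,4,5-trimethoxyphenyl)-2,3-dihydro-1-benzofuran-5-yl]prop-2-enoate | COc1cc([C@@H]2Oc3ccc(/C=C/C(=O)OC)cc3[C@H]2CO)cc(OC)c1OC | intermediate
16 | (E)-3-[(2R,3S)-3-(hydroxymethyl)-2-(3,4,5-trimethoxyphenyl)-2,3-dihydro-1-benzofuran-5-yl]prop-2-enal | COc1cc([C@@H]2Oc3ccc(/C=C/C=O)cc3[C@H]2CO)cc(OC)c1OC | intermediate
17 | (E)-3-[(2R,3S)-3-(hydroxymethyl)-2-(3,4,5-trimethoxyphenyl)-2,3-dihydro-1-benzofuran-5-yl]prop-2-en-1-ol | COc1cc([C@@H]2Oc3ccc(/C=C/CO)cc3[C@H]2CO)cc(OC)c1OC | target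

## Step count and least certain steps

Total: 9 steps. Longest linear sequence: 8 steps (steps 1, 2, 4, 5, 6, 7, 8 and 9 from alkyne 1); step 3 is a one-step side branch.

**Step 6 (key step, proposed new method).** Three things may go wrong.
- The ring may open in the wrong direction: the bond from the methylene carbon to the ring-B-bearing carbon breaks, helped by the ortho hydroxyl, and that path cannot end in ring closure.
- Ring A or the phenol ring may be mercurated and use up the electrophile.
- The CF3CO2H released may open the ring by protonation, leaving hydrogen instead of mercury on C9.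

The fallback separates the two events and uses only known reaction types. It sets out from phenol 9 and comes back at 13. Acetylation (Ac2O, pyridine) gives the aryl acetate F1. Its ring B is now clearly electron-poor, so the known intermolecular methoxymercuration of a trans-1,2-diarylcyclopropane (Hg(OCOCF3)2, MeOH–CH2Cl2) should open the ring only towards the carbon bearing ring A, with inversion. This gives the alkylmercuric trifluoroacetate F2 (not isolated) and, after chloride exchange, the acyclic alkylmercuric chloride F3. Oxidative demercuration as in step 7 leads through the hydroperoxide F4 (not isolated) to the primary alcohol F5. K2CO3 in MeOH frees the phenol F6, which is not isolated. A catalytic amount of TsOH in CH2Cl2 then ionises the benzylic methyl ether and the phenol closes the ring trans to the retained C3 substituent, giving 13.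

**Step 2.** The remote auxiliary may discriminate poorly between the two alkene faces, so much material could be lost to the unwanted diastereomer. Diazomethane also limits the scale. The fallback replaces auxiliary control by catalyst control; it sets out from alkyne 1 and returns at 8.
- Hydroxymethylation (n-BuLi, paraformaldehyde) gives the propargylic alcohol F7.
- Semi-hydrogenation over Pd/CaCO3 poisoned with Pb(OAc)2 gives the (Z)-allylic alcohol F8.
- Phosphorylation (ClP(O)(OEt)2, pyridine) gives the allylic phosphate F9.
- The known enantioselective borylative ring closure catalysed by monovalent copper (CuCl, a chiral bisphosphine, B2pin2, KOt-Bu, THF) gives the trans pinacol boronate F10; the ligand enantiomer is chosen for the (1S,2S) series.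
- Suzuki–Miyaura coupling of F10 with 7 (Pd(OAc)2, PCy3, K3PO4, toluene–water) gives 8.

**Step 4.** Transmetalation of the hindered, very stable dioxaborolane may be slow. The arylpalladium iodide then has time to be reduced, and zerovalent palladium may begin to insert into the C–Br bonds of 7 and 8, leading to oligomers. The fallback changes the boron partner; it sets out from 5 and returns at 8. Reductive cleavage of the auxiliary with LiAlH4 gives the lithium trihydridoborate F11 (not isolated), and acidic hydrolysis gives the free boronic acid F12, with diol 2 recovered. F12 is coupled with 7 under aqueous conditions (Pd(OAc)2, PCy3, K3PO4, toluene–water, 80 °C), where a free cyclopropylboronic acid transmetalates readily and with retention.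

**Step 7.** Hydrogen-atom transfer to the C9 radical from the alkylmercuric hydride or the solvent may outrun capture by oxygen, giving reductive instead of oxidative demercuration. The fallback traps the radical with a persistent radical instead of a gas; it sets out from 11 and returns at 13. NaBH4 in DMF under argon with an excess of TEMPO gives the alkoxyamine F13, the same compound as A9. Zn in AcOH–THF–water cleaves the N–O bond to give 13.

## Further compounds

F1 | step 6 | 4-bromo-2-[(1S,2S)-2-(3,4,5-trimethoxyphenyl)cyclopropyl]phenyl acetate | COc1cc([C@H]2C[C@@H]2c3cc(Br)ccc3OC(C)=O)cc(OC)c1OC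
F2 | step 6 | {(2R,3R)-2-[2-(acetyloxy)-5-bromophenyl]-3-methoxy-3-(3,4,5-trimethoxyphenyl)propyl}mercury trifluoroacetate | COc1cc([C@H](OC)[C@H](C[Hg]OC(=O)C(F)(F)F)c2cc(Br)ccc2OC(C)=O)cc(OC)c1OC
F3 | step 6 | chloro{(2R,3R)-2-[2-(acetyloxy)-5-bromophenyl]-3-methoxy-3-(3,4,5-trimethoxyphenyl)propyl}mercury | COc1cc([C@H](OC)[C@H](C[Hg]Cl)c2cc(Br)ccc2OC(C)=O)cc(OC)c1OC
F4 | step 6 | 4-bromo-2-[(1R,2S)-3-hydroperoxy-1-methoxy-1-(3,4,5-trimethoxyphenyl)propan-2-yl]phenyl acetate | COc1cc([C@H](OC)[C@H](COO)c2cc(Br)ccc2OC(C)=O)cc(OC)c1OC
F5 | step 6 | 4-bromo-2-[(1R,2S)-3-hydroxy-1-methoxy-1-(3,4,5-trimethoxyphenyl)propan-2-yl]phenyl acetate | COc1cc([C@H](OC)[C@H](CO)c2cc(Br)ccc2OC(C)=O)cc(OC)c1OC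
F6 | step 6 | 4-bromo-2-[(1R,2S)-3-hydroxy-1-methoxy-1-(3,4,5-trimethoxyphenyl)propan-2-yl]phenol | COc1cc([C@H](OC)[C@H](CO)c2cc(Br)ccc2O)cc(OC)c1OC
F7 | step 2 | 3-(3,4,5-trimethoxyphenyl)prop-2-yn-1-ol | COc1cc(C#CCO)cc(OC)c1OC
F8 | step 2 | (Z)-3-(3,4,5-trimethoxyphenyl)prop-2-en-1-ol | COc1cc(/C=C\CO)cc(OC)c1OC
F9 | step 2 | diethyl (Z)-3-(3,4,5-trimethoxyphenyl)prop-2-en-1-yl phosphate | CCOP(=O)(OCC)OC/C=C\c1cc(OC)c(OC)c(OC)c1
F10 | step 2 | 4,4,5,5-tetramethyl-2-[(1S,2S)-2-(3,4,5-trimethoxyphenyl)cyclopropyl]-1,3,2-dioxaborolane | COc1cc([C@H]2C[C@@H]2B3OC(C)(C)C(C)(C)O3)cc(OC)c1OC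
F11 | step 4 | lithium trihydrido[(1S,2S)-2-(3,4,5-trimethoxyphenyl)cyclopropyl]borate | [Li+].COc1cc([C@H]2C[C@@H]2[BH3-])cc(OC)c1OC
F12 | step 4 | [(1S,2S)-2-(3,4,5-trimethoxyphenyl)cyclopropyl]boronic acid | COc1cc([C@H]2C[C@@H]2B(O)O)cc(OC)c1OC
F13 | step 7 | 1-{[(2R,3S)-5-bromo-2-(3,4,5-trimethoxyphenyl)-2,3-dihydro-1-benzofuran-3-yl]methoxy}-2,2,6,6-tetramethylpiperidine | COc1cc([C@@H]2Oc3ccc(Br)cc3[C@H]2CON4C(C)(C)CCCC4(C)C)cc(OC)c1OC
A1 | alternative 1 | (E)-4-bromo-2-(2-nitroethenyl)phenol | Oc1ccc(Br)cc1/C=C/[N+](=O)[O-]
A2 | alternative 1 | dimethyl[(3,4,5-trimethoxyphenyl)methyl]sulfonium bromide | COc1cc(C[S+](C)C)cc(OC)c1OC.[Br-]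
A3 | alternative 1 | (2R,3S)-5-bromo-3-(nitromethyl)-2-(3,4,5-trimethoxyphenyl)-2,3-dihydro-1-benzofuran | COc1cc([C@@H]2Oc3ccc(Br)cc3[C@H]2C[N+](=O)[O-])cc(OC)c1OC
A4 | alternative 1 | (2R,3R)-5-bromo-2-(3,4,5-trimethoxyphenyl)-2,3-dihydro-1-benzofuran-3-carbaldehyde | COc1cc([C@@H]2Oc3ccc(Br)cc3[C@H]2C=O)cc(OC)c1OC
A5 | alternative 2 | methyl 2-{5-bromo-2-[(3,4,5-trimethoxyphenyl)methoxy]phenyl}-2-diazoacetate | COC(=O)C(=[N+]=[N-])c1cc(Br)ccc1OCc1cc(OC)c(OC)c(OC)c1
A6 | alternative 2 | methyl (2R,3S)-5-bromo-2-(3,4,5-trimethoxyphenyl)-2,3-dihydro-1-benzofuran-3-carboxylate (cis) | COc1cc([C@@H]2Oc3ccc(Br)cc3[C@@H]2C(=O)OC)cc(OC)c1OC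
A7 | alternative 2 | methyl (2R,3R)-5-bromo-2-(3,4,5-trimethoxyphenyl)-2,3-dihydro-1-benzofuran-3-carboxylate (trans) | COc1cc([C@@H]2Oc3ccc(Br)cc3[C@H]2C(=O)OC)cc(OC)c1OC
A8 | alternative 3 | 4-bromo-2-iodo-1-{[(1R)-1-(3,4,5-trimethoxyphenyl)prop-2-en-1-yl]oxy}benzene | COc1cc([C@@H](C=C)Oc2ccc(Br)cc2I)cc(OC)c1OC
A9 | alternative 3 | 1-{[(2R,3S)-5-bromo-2-(3,4,5-trimethoxyphenyl)-2,3-dihydro-1-benzofuran-3-yl]methoxy}-2,2,6,6-tetramethylpiperidine | COc1cc([C@@H]2Oc3ccc(Br)cc3[C@H]2CON4C(C)(C)CCCC4(C)C)cc(OC)c1OC
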